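**Retrosynthetic overview**
1. Target 26 ⇐ 24: the oxolane is closed last (silyl ether cleavage, acetal hydrolysis, lactol acetylation). The side-chain acetate comes from an SN2 inversion, and the two adjacent centres from an enamine anti-aldol of aldehyde 18 with methyl glyoxylate.
2. 18 ⇐ 16 + 17: the bond between the quaternary hydroazulene carbon and the future oxolane C-4 is made by a chiral-amine/organic-photocatalyst Giese coupling of a tertiary radical with an enal iminium ion (new step).
3. 16 ⇐ 13: methyl addition to the cis-hydroazulenone and conversion of the tertiary alcohol into its cesium oxalate.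
4. 13 ⇐ 12 ⇐ 10: the seven-membered ring by intramolecular Pd-catalysed ketone α-alkenylation; the first stereocentre by organocatalytic transfer hydrogenation of cyclopentenone 10.
5. 10 ⇐ 1 + 2 + 4: cyclopentenone by aldol cyclisation of a 1,4-diketone. Ring order: five-membered carbocycle, seven-membered carbocycle, oxolane.

Assumption: the enantiomer named for each chiral organocatalyst is the one its accepted stereochemical model predicts for the product drawn (for step 10 by analogy with (S)-proline); the mirror-image catalyst is used if an optical-rotation check shows the opposite sense.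

**Step 1**
Reactants: 1 isobutyric acid; 2 (5-chloropent-1-yn-1-yl)trimethylsilane
Product: 3 2,2-dimethyl-7-(trimethylsilyl)hept-6-ynoic acid
Conditions: LiN(i-Pr)2 (2.2 equiv), THF, 0 → 45 °C; then 2, NaI (10 mol%), DMPU, 20 °C; aq. HCl work-up
Reagents that add atoms: none
Why: SN2 alkylation of the carboxylic acid dianion (enediolate) by the primary halide builds the gem-dimethyl quaternary carbon, the silyl group keeping the alkyne C–H from quenching the dianion.

**Step 2**
Reactants: 3 2,2-dimethyl-7-(trimethylsilyl)hept-6-ynoic acid; 4 2-(2-bromoethyl)-2-methyl-1,3-dioxolane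
Product: 7 4,4-dimethyl-1-(2-methyl-1,3-dioxolan-2-yl)-9-(trimethylsilyl)non-8-yn-3-one, via acid chloride 5 (not isolated), via Grignard reagent 6 (not isolated)
Conditions: 3, (COCl)2, DMF (cat.), CH2Cl2, 20 °C, evaporate; separately 4, Mg, THF, 25 °C; combine with CuI (10 mol%), THF, −30 °C
Reagents that add atoms: oxalyl chloride ClC(=O)C(=O)Cl (the Cl of 5); magnesium [Mg] (the Mg of 6)
Why: Copper-catalysed acylation of a Grignard reagent by a hindered acid chloride stops cleanly at the ketone and installs the masked 1,4-diketone.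

**Step 3**
Reactants: 7 4,4-dimethyl-1-(2-methyl-1,3-dioxolan-2-yl)-9-(trimethylsilyl)non-8-yn-3-one
Product: 10 3-(2-methylhept-6-yn-2-yl)cyclopent-2-en-1-one, via silyl diketone 8 (not isolated), via alkynyl diketone 9 (not isolated)
Conditions: 2 M HCl, THF, 20 °C; then KOH, MeOH, 20 → 65 °C
Reagents that add atoms: water O
Why: Acetal hydrolysis followed by base-mediated intramolecular aldol condensation (only the methyl ketone enolate can form a five-membered ring) gives the 3-substituted cyclopentenone, and methanolic KOH also removes the alkynyl silyl group.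

**Step 4**
Reactants: 10 3-(2-methylhept-6-yn-2-yl)cyclopent-2-en-1-one
Product: 11 (3R)-3-(2-methylhept-6-yn-2-yl)cyclopentan-1-one
Conditions: (2S,5S)-5-benzyl-3-methyl-2-(5-methylfuran-2-yl)imidazolidin-4-one·Cl3CCO2H (20 mol%), di-tert-butyl 2,6-dimethyl-1,4-dihydropyridine-3,5-dicarboxylate (1.1 equiv), Et2O, 0 °C
Reagents that add atoms: none
Why: Organocatalytic iminium-ion transfer hydrogenation (MacMillan type): the Hantzsch ester delivers hydride to one face of the β-carbon of the chiral iminium ion, which sets the first stereocentre (R, the future ring-fusion carbon next to the gem-dimethyl group).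

**Step 5**
Reactants: 11 (3R)-3-(2-methylhept-6-yn-2-yl)cyclopentan-1-one
Product: 12 (3R)-3-(6-iodo-2-methylhept-6-en-2-yl)cyclopentan-1-one
Conditions: NaI (1.5 equiv), Me3SiCl (1.5 equiv), H2O (0.75 equiv), MeCN, 20 °C
Reagents that add atoms: sodium iodide [Na+].[I-]
Why: Markovnikov hydroiodination of the terminal alkyne by HI generated in situ gives the 2-iodo-1-alkene needed for ring closure without touching the ketone.

**Step 6**
Reactants: 12 (3R)-3-(6-iodo-2-methylhept-6-en-2-yl)cyclopentan-1-one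
Product: 13 (3aR,8aS)-4,4-dimethyl-8-methylideneoctahydroazulen-1(2H)-one
Conditions: Pd(PPh3)4 (10 mol%), t-BuOK (1.6 equiv), THF/t-BuOH, 20 °C
Reagents that add atoms: none
Why: Piers-type intramolecular α-alkenylation of a ketone enolate (oxidative addition of zerovalent palladium into the C–I bond, C-bound Pd enolate, reductive elimination) closes the seven-membered ring; only the enolate towards C-2 can reach the alkenyl-Pd, and the tether delivers to its own face so the ring fusion is cis (also the more stable epimer), setting the second ring-fusion centre (S).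

**Step 7**
Reactants: 13 (3aR,8aS)-4,4-dimethyl-8-methylideneoctahydroazulen-1(2H)-one
Product: 14 (3aR,8aS)-1,4,4-trimethyl-8-methylidenedecahydroazulen-1-ol (both C-1 epimers)
Conditions: MeMgBr, CeCl3, THF, −78 → 0 °C
Reagents that add atoms: methylmagnesium bromide C[Mg]Br
Why: Organocerium (Imamoto) 1,2-addition is non-basic enough to avoid enolisation or migration of the β,γ-alkene; the carbinol configuration is irrelevant because this carbon becomes a radical in step 9.

**Step 8**
Reactants: 14 (3aR,8aS)-1,4,4-trimethyl-8-methylidenedecahydroazulen-1-ol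
Product: 16 cesium 2-oxo-2-{[(3aR,8aS)-1,4,4-trimethyl-8-methylidenedecahydroazulen-1-yl]oxy}acetate, via methyl oxalate 15 (not isolated)
Conditions: ClC(O)CO2Me, Et3N, DMAP (cat.), CH2Cl2, 0 °C; then CsOH (1 M aq.), THF, 20 °C
Reagents that add atoms: methyl chlorooxoacetate COC(=O)C(=O)Cl; cesium hydroxide [Cs+].[OH-]
Why: Acylation of the tertiary alcohol and selective saponification of the unhindered methyl ester give the bench-stable cesium tert-alkyl oxalate, an established tertiary-radical precursor.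

**Step 9**
Reactants: 16 cesium 2-oxo-2-{[(3aR,8aS)-1,4,4-trimethyl-8-methylidenedecahydroazulen-1-yl]oxy}acetate; 17 (E)-4,4-dimethoxybut-2-enal
Product: 18 (3R)-4,4-dimethoxy-3-[(1R,3aR,8aS)-1,4,4-trimethyl-8-methylidenedecahydroazulen-1-yl]butanal
Conditions: 17 (2 equiv), 2,4,5,6-tetrakis(carbazol-9-yl)isophthalonitrile (2 mol%), (S)-2-{bis[3,5-bis(trifluoromethyl)phenyl][(tert-butyldimethylsilyl)oxy]methyl}pyrrolidine (20 mol%), PhCO2H (20 mol%), DME/H2O 10:1, 450 nm LEDs, 20 °C
Reagents that add atoms: none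
Why: Proposed new method: the chiral secondary amine turns 17 into an (E)-iminium ion far more electrophilic than the free enal, the excited organic photocatalyst oxidises the oxalate (loss of two CO2) to the tertiary radical, which adds through its convex face (sets the quaternary carbon as R, substrate control) to the iminium β-carbon on the Si face left open by the diarylmethyl shield (sets C-3 of 18 as R, catalyst control), and the resulting radical cation is reduced by the reduced photocatalyst to the enamine, which hydrolyses; the closest known reaction types are Giese fragment couplings of tert-alkyl oxalates with uncatalysed acceptors and enantioselective iminium-ion trapping of stabilised radicals by chiral amines.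

**Step 10**
Reactants: 18 (3R)-4,4-dimethoxy-3-[(1R,3aR,8aS)-1,4,4-trimethyl-8-methylidenedecahydroazulen-1-yl]butanal; 19 methyl glyoxylate
Product: 21 methyl (2R,3R,4R)-2-hydroxy-3-(hydroxymethyl)-5,5-dimethoxy-4-[(1R,3aR,8aS)-1,4,4-trimethyl-8-methylidenedecahydroazulen-1-yl]pentanoate, via aldol aldehyde 20 (not isolated)
Conditions: (S)-bis[3,5-bis(trifluoromethyl)phenyl](pyrrolidin-2-yl)methanol (10 mol%), 19 (3 equiv), MeCN/H2O, 4 °C; then NaBH4, MeOH, −40 °C
Reagents that add atoms: none
Why: Diarylprolinol-catalysed enamine cross-aldol with a non-enolisable glyoxylate through a hydrogen-bonded anti transition state (List–Houk type) lets the catalyst fix both the enamine face (C-3) and the glyoxylate face (C-2, R at this stage), and in-flask borohydride reduction removes the epimerisable aldehyde.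

**Step 11**
Reactants: 21 methyl (2R,3R,4R)-2-hydroxy-3-(hydroxymethyl)-5,5-dimethoxy-4-[(1R,3aR,8aS)-1,4,4-trimethyl-8-methylidenedecahydroazulen-1-yl]pentanoate
Product: 22 methyl (2R,3R,4R)-3-{[(tert-butyldimethylsilyl)oxy]methyl}-2-hydroxy-5,5-dimethoxy-4-[(1R,3aR,8aS)-1,4,4-trimethyl-8-methylidenedecahydroazulen-1-yl]pentanoate
Conditions: TBSCl (1.1 equiv), imidazole, CH2Cl2, 0 °C
Reagents that add atoms: tert-butyldimethylsilyl chloride CC(C)(C)[Si](C)(C)Cl
Why: Chemoselective silylation of the primary alcohol over the deactivated secondary α-hydroxy ester blocks γ-lactonisation and leaves only the C-2 hydroxyl free.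

**Step 12**
Reactants: 22 methyl (2R,3R,4R)-3-{[(tert-butyldimethylsilyl)oxy]methyl}-2-hydroxy-5,5-dimethoxy-4-[(1R,3aR,8aS)-1,4,4-trimethyl-8-methylidenedecahydroazulen-1-yl]pentanoate
Product: 24 methyl (2S,3R,4R)-2-acetoxy-3-{[(tert-butyldimethylsilyl)oxy]methyl}-5,5-dimethoxy-4-[(1R,3aR,8aS)-1,4,4-trimethyl-8-methylidenedecahydroazulen-1-yl]pentanoate, via triflate 23 (not isolated)
Conditions: Tf2O, 2,6-lutidine, CH2Cl2, −78 °C; then Bu4NOAc, MeCN, −40 → 0 °C
Reagents that add atoms: trifluoromethanesulfonic anhydride O=S(=O)(OS(=O)(=O)C(F)(F)F)C(F)(F)F (the triflyl group of 23); tetrabutylammonium acetate CCCC[N+](CCCC)(CCCC)CCCC.CC(=O)[O-]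
Why: SN2 displacement of an α-triflyloxy ester by acetate goes with clean inversion (2R to 2S) and installs the side-chain acetate with the configuration of the target.

**Step 13**
Reactants: 24 methyl (2S,3R,4R)-2-acetoxy-3-{[(tert-butyldimethylsilyl)oxy]methyl}-5,5-dimethoxy-4-[(1R,3aR,8aS)-1,4,4-trimethyl-8-methylidenedecahydroazulen-1-yl]pentanoate
Product: 26 CNP0222222.1 (methyl (2S)-2-acetoxy-2-[(3R,4R,5R)-5-acetoxy-4-[(1R,3aR,8aS)-1,4,4-trimethyl-8-methylidenedecahydroazulen-1-yl]oxolan-3-yl]acetate), via lactol 25 (not isolated)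
Conditions: HF (48 % aq.), MeCN, 0 → 20 °C; then Ac2O, pyridine, DMAP (cat.), CH2Cl2, 0 °C
Reagents that add atoms: water O; acetic anhydride CC(=O)OC(C)=O
Why: Acidic desilylation and acetal hydrolysis free the primary alcohol and the aldehyde, which close kinetically to the γ-lactol (the only free hydroxyl; the 3,4-cis relation was fixed in steps 9 and 10), and acetylation gives the anomeric acetate trans to the bulky neighbouring substituent (5R).

**Compound list**
1 | isobutyric acid | CC(C)C(=O)O | starting material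
2 | (5-chloropent-1-yn-1-yl)trimethylsilane | C[Si](C)(C)C#CCCCCl | starting material
3 | 2,2-dimethyl-7-(trimethylsilyl)hept-6-ynoic acid | C[Si](C)(C)C#CCCCC(C)(C)C(=O)O | intermediate
4 | 2-(2-bromoethyl)-2-methyl-1,3-dioxolane | CC1(CCBr)OCCO1 | starting material
5 | 2,2-dimethyl-7-(trimethylsilyl)hept-6-ynoyl chloride | C[Si](C)(C)C#CCCCC(C)(C)C(=O)Cl | intermediate (not isolated)
6 | [2-(2-methyl-1,3-dioxolan-2-yl)ethyl]magnesium bromide | CC1(CC[Mg]Br)OCCO1 | intermediate (not isolated)
7 | 4,4-dimethyl-1-(2-methyl-1,3-dioxolan-2-yl)-9-(trimethylsilyl)non-8-yn-3-one | C[Si](C)(C)C#CCCCC(C)(C)C(=O)CCC1(C)OCCO1 | intermediate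
8 | 6,6-dimethyl-11-(trimethylsilyl)undec-10-yne-2,5-dione | CC(=O)CCC(=O)C(C)(C)CCCC#C[Si](C)(C)C | intermediate (not isolated)
9 | 6,6-dimethylundec-10-yne-2,5-dione | CC(=O)CCC(=O)C(C)(C)CCCC#C | intermediate (not isolated)
10 | 3-(2-methylhept-6-yn-2-yl)cyclopent-2-en-1-one | C#CCCCC(C)(C)C1=CC(=O)CC1 | intermediate
11 | (3R)-3-(2-methylhept-6-yn-2-yl)cyclopentan-1-one | C#CCCCC(C)(C)[C@@H]1CCC(=O)C1 | intermediate
12 | (3R)-3-(6-iodo-2-methylhept-6-en-2-yl)cyclopentan-1-one | C=C(I)CCCC(C)(C)[C@@H]1CCC(=O)C1 | intermediate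
13 | (3aR,8aS)-4,4-dimethyl-8-methylideneoctahydroazulen-1(2H)-one | C=C1CCCC(C)(C)[C@@H]2CCC(=O)[C@H]12 | intermediate
14 | (3aR,8aS)-1,4,4-trimethyl-8-methylidenedecahydroazulen-1-ol (both C-1 epimers) | C=C1CCCC(C)(C)[C@@H]2CCC(C)(O)[C@H]12 | intermediate
15 | methyl (3aR,8aS)-1,4,4-trimethyl-8-methylidenedecahydroazulen-1-yl oxalate | C=C1CCCC(C)(C)[C@@H]2CCC(C)(OC(=O)C(=O)OC)[C@H]12 | intermediate (not isolated)
16 | cesium 2-oxo-2-{[(3aR,8aS)-1,4,4-trimethyl-8-methylidenedecahydroazulen-1-yl]oxy}acetate | C=C1CCCC(C)(C)[C@@H]2CCC(C)(OC(=O)C(=O)[O-])[C@H]12.[Cs+] | intermediate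
17 | (E)-4,4-dimethoxybut-2-enal | COC(OC)/C=C/C=O | starting material
18 | (3R)-4,4-dimethoxy-3-[(1R,3aR,8aS)-1,4,4-trimethyl-8-methylidenedecahydroazulen-1-yl]butanal | C=C1CCCC(C)(C)[C@@H]2CC[C@@](C)([C@@H](CC=O)C(OC)OC)[C@H]12 | intermediate
19 | methyl glyoxylate | COC(=O)C=O | starting material
20 | methyl (2R,3S,4R)-3-formyl-2-hydroxy-5,5-dimethoxy-4-[(1R,3aR,8aS)-1,4,4-trimethyl-8-methylidenedecahydroazulen-1-yl]pentanoate | C=C1CCCC(C)(C)[C@@H]2CC[C@@](C)([C@H](C(OC)OC)[C@H](C=O)[C@@H](O)C(=O)OC)[C@H]12 | intermediate (not isolated)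
21 | methyl (2R,3R,4R)-2-hydroxy-3-(hydroxymethyl)-5,5-dimethoxy-4-[(1R,3aR,8aS)-1,4,4-trimethyl-8-methylidenedecahydroazulen-1-yl]pentanoate | C=C1CCCC(C)(C)[C@@H]2CC[C@@](C)([C@H](C(OC)OC)[C@H](CO)[C@@H](O)C(=O)OC)[C@H]12 | intermediate
22 | methyl (2R,3R,4R)-3-{[(tert-butyldimethylsilyl)oxy]methyl}-2-hydroxy-5,5-dimethoxy-4-[(1R,3aR,8aS)-1,4,4-trimethyl-8-methylidenedecahydroazulen-1-yl]pentanoate | C=C1CCCC(C)(C)[C@@H]2CC[C@@](C)([C@H](C(OC)OC)[C@H](CO[Si](C)(C)C(C)(C)C)[C@@H](O)C(=O)OC)[C@H]12 | intermediate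
23 | methyl (2R,3R,4R)-3-{[(tert-butyldimethylsilyl)oxy]methyl}-5,5-dimethoxy-2-{[(trifluoromethyl)sulfonyl]oxy}-4-[(1R,3aR,8aS)-1,4,4-trimethyl-8-methylidenedecahydroazulen-1-yl]pentanoate | C=C1CCCC(C)(C)[C@@H]2CC[C@@](C)([C@H](C(OC)OC)[C@H](CO[Si](C)(C)C(C)(C)C)[C@@H](OS(=O)(=O)C(F)(F)F)C(=O)OC)[C@H]12 | intermediate (not isolated)
24 | methyl (2S,3R,4R)-2-acetoxy-3-{[(tert-butyldimethylsilyl)oxy]methyl}-5,5-dimethoxy-4-[(1R,3aR,8aS)-1,4,4-trimethyl-8-methylidenedecahydroazulen-1-yl]pentanoate | C=C1CCCC(C)(C)[C@@H]2CC[C@@](C)([C@H](C(OC)OC)[C@H](CO[Si](C)(C)C(C)(C)C)[C@H](OC(C)=O)C(=O)OC)[C@H]12 | intermediate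
25 | methyl (2S)-2-acetoxy-2-[(3R,4R)-5-hydroxy-4-[(1R,3aR,8aS)-1,4,4-trimethyl-8-methylidenedecahydroazulen-1-yl]oxolan-3-yl]acetate (both anomers) | C=C1CCCC(C)(C)[C@@H]2CC[C@@](C)([C@@H]3C(O)OC[C@@H]3[C@H](OC(C)=O)C(=O)OC)[C@H]12 | intermediate (not isolated)
26 | CNP0222222.1, methyl (2S)-2-acetoxy-2-[(3R,4R,5R)-5-acetoxy-4-[(1R,3aR,8aS)-1,4,4-trimethyl-8-methylidenedecahydroazulen-1-yl]oxolan-3-yl]acetate | C=C1CCCC(C)(C)[C@@H]2CC[C@@](C)([C@@H]3[C@@H](OC(C)=O)OC[C@@H]3[C@H](OC(C)=O)C(=O)OC)[C@H]12 | target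

**Step count and risks**
Total step count: 13. Longest linear sequence: 13 (from 1; compounds 2, 4, 17 and 19 are purchased).

The three steps most likely to fail:

Step 9 (the proposed new coupling) may suffer from uncatalysed addition of the radical to free enal 17, or from a mismatch between the catalyst and the chiral radical, either of which lowers the selectivity at C-3. The fallback uses known chemistry and gives up catalyst control. It sets out from 16, which is coupled under the established conditions for tert-alkyl oxalates (2,4,5,6-tetrakis(carbazol-9-yl)isophthalonitrile, DME/DMF, H2O, blue LEDs, 60 °C) with the achiral acceptor methyl (E)-4,4-dimethoxybut-2-enoate. This gives methyl (3R)-4,4-dimethoxy-3-[(1R,3aR,8aS)-1,4,4-trimethyl-8-methylidenedecahydroazulen-1-yl]butanoate F1 together with its (3S) epimer F2; the quaternary centre is still set by the convex face of the radical, but C-3 is not controlled. After chromatographic separation, F1 is reduced with i-Bu2AlH (toluene, −78 °C) and comes back to the route at aldehyde 18.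

Step 6 (seven-membered ring by Pd-catalysed α-alkenylation) may fail through slow closure of the larger ring, reduction of the alkenyl iodide, or base-induced migration of the new exocyclic alkene. The fallback replaces the basic enolate coupling by a neutral gold-catalysed 7-exo-dig cyclisation of a silyl enol ether, which is known chemistry. It sets out from 11, which is silylated (TBSOTf, Et3N, CH2Cl2) to tert-butyldimethyl{[(3R)-3-(2-methylhept-6-yn-2-yl)cyclopent-1-en-1-yl]oxy}silane F3 and its regioisomer tert-butyldimethyl{[(4R)-4-(2-methylhept-6-yn-2-yl)cyclopent-1-en-1-yl]oxy}silane F4. Only F3 can cyclise under AuCl[P(C≡C–SiAr3)3]/AgNTf2 (Ar = 3,5-di-tert-butyl-4-methoxyphenyl) in CH2Cl2/MeOH, and it comes back to the route at ketone 13. F4 is hydrolysed to 11 on acidic work-up and recycled.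

Step 12 (inversion at the hindered α-carbon) may be diverted by E2 elimination to the alkylidene ester or by attack of an acetal oxygen on the triflate. The fallback avoids a leaving group at this carbon and inverts it by oxidation and reduction. It sets out from 22, which is oxidised with Dess–Martin periodinane (NaHCO3, CH2Cl2) to methyl (3R,4R)-3-{[(tert-butyldimethylsilyl)oxy]methyl}-5,5-dimethoxy-2-oxo-4-[(1R,3aR,8aS)-1,4,4-trimethyl-8-methylidenedecahydroazulen-1-yl]pentanoate F5. Felkin–Anh reduction with LiBH(s-Bu)3 (THF, −78 °C; hydride anti to the large C-4 branch) gives methyl (2S,3R,4R)-3-{[(tert-butyldimethylsilyl)oxy]methyl}-2-hydroxy-5,5-dimethoxy-4-[(1R,3aR,8aS)-1,4,4-trimethyl-8-methylidenedecahydroazulen-1-yl]pentanoate F6. Acetylation (Ac2O, pyridine, DMAP) comes back to the route at 24.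

**Further compounds**
F1 | step 9 | methyl (3R)-4,4-dimethoxy-3-[(1R,3aR,8aS)-1,4,4-trimethyl-8-methylidenedecahydroazulen-1-yl]butanoate | C=C1CCCC(C)(C)[C@@H]2CC[C@@](C)([C@@H](CC(=O)OC)C(OC)OC)[C@H]12
F2 | step 9 | methyl (3S)-4,4-dimethoxy-3-[(1R,3aR,8aS)-1,4,4-trimethyl-8-methylidenedecahydroazulen-1-yl]butanoate | C=C1CCCC(C)(C)[C@@H]2CC[C@@](C)([C@H](CC(=O)OC)C(OC)OC)[C@H]12
F3 | step 6 | tert-butyldimethyl{[(3R)-3-(2-methylhept-6-yn-2-yl)cyclopent-1-en-1-yl]oxy}silane | C#CCCCC(C)(C)[C@@H]1CCC(O[Si](C)(C)C(C)(C)C)=C1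
F4 | step 6 | tert-butyldimethyl{[(4R)-4-(2-methylhept-6-yn-2-yl)cyclopent-1-en-1-yl]oxy}silane | C#CCCCC(C)(C)[C@@H]1CC=C(O[Si](C)(C)C(C)(C)C)C1
F5 | step 12 | methyl (3R,4R)-3-{[(tert-butyldimethylsilyl)oxy]methyl}-5,5-dimethoxy-2-oxo-4-[(1R,3aR,8aS)-1,4,4-trimethyl-8-methylidenedecahydroazulen-1-yl]pentanoate | C=C1CCCC(C)(C)[C@@H]2CC[C@@](C)([C@H](C(OC)OC)[C@H](CO[Si](C)(C)C(C)(C)C)C(=O)C(=O)OC)[C@H]12
F6 | step 12 | methyl (2S,3R,4R)-3-{[(tert-butyldimethylsilyl)oxy]methyl}-2-hydroxy-5,5-dimethoxy-4-[(1R,3aR,8aS)-1,4,4-trimethyl-8-methylidenedecahydroazulen-1-yl]pentanoate | C=C1CCCC(C)(C)[C@@H]2CC[C@@](C)([C@H](C(OC)OC)[C@H](CO[Si](C)(C)C(C)(C)C)[C@H](O)C(=O)OC)[C@H]12
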